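Everything rests on opening the seven-membered ring at C6–C7. In the target, C6 (attached to the ring-fusion carbon C5) and C9 (attached to C10) are both oxygenated, so C6 can be an acyl radical and C7 the CH2 terminus of a C9 isopropenyl ketone: a nucleophilic radical facing an electron-poor alkene across the future ring. One 7-endo cyclisation closes the cycloheptane as a trans-fused 6,9-dione. The precursor is a cyclopentane carrying the C1 methyl quaternary centre, the free C4 isopropyl carbinol, a phenyl selenoester at C5 and, trans to it on C1, the CH2–CO–C(CH3)=CH2 arm.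

Key step: step 13

Remark: ring atoms carry daucane numbers (C1 quaternary C–CH3, C2, C3, C4 carbinol, C5 fusion CH, C6–C10 around the seven-membered ring); the tertiary C4 hydroxyl is carried unprotected because it should be inert to the reagents used and must be free to direct the reduction in step 14; the chiral NHC–silver complex of step 1 is a catalyst prepared separately.

Step 1
Reactants: 1 3-methylcyclopent-2-en-1-one; 2 ethynyltrimethylsilane
Product: 5 (S)-trimethyl({3-methyl-3-[1-(trimethylsilyl)ethenyl]cyclopent-1-en-1-yl}oxy)silane, via vinylalane 3 (not isolated), via aluminium enolate 4 (not isolated)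
Conditions: 2, DIBAL-H, hexane, 55 °C; then 1, Cu(OTf)2 (5 mol %), chiral sulfonate-NHC–Ag(I) complex (2.5 mol %, enantiomer giving 3S), THF, −78 °C; then TMSOTf, −78 → 0 °C
Reagents that add atoms: trimethylsilyl trifluoromethanesulfonate, C[Si](C)(C)OS(=O)(=O)C(F)(F)F
Why: Hydroalumination places aluminium on the silicon-bearing alkyne carbon, the NHC–Cu catalysed asymmetric conjugate addition of this alkenylalane to the β-methyl enone sets the quaternary centre C1 by catalyst control, and O-silylation of the aluminium enolate locks the enolate regiochemistry toward C5.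

Step 2
Reactants: 5 silyl enol ether; 6 formaldehyde
Product: 7 (2S,3S)-2-(hydroxymethyl)-3-methyl-3-[1-(trimethylsilyl)ethenyl]cyclopentan-1-one
Conditions: 37 % aq. HCHO, Yb(OTf)3 (10 mol %), THF, 22 °C
Reagents that add atoms: none
Why: Lanthanide-triflate catalysed Mukaiyama aldol hydroxymethylation in aqueous medium, in which formaldehyde should attack the enol ether face anti to the bulky silylvinyl group on the adjacent quaternary carbon, so that C6 ends up cis to the C1 methyl, which is also the more stable arrangement.

Step 3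
Reactants: 7 hydroxymethyl ketone
Product: 8 (2S,3S)-2-{[tert-butyl(diphenyl)silyl]oxymethyl}-3-methyl-3-[1-(trimethylsilyl)ethenyl]cyclopentan-1-one
Conditions: TBDPSCl, imidazole, CH2Cl2, 0 → 22 °C
Reagents that add atoms: tert-butyl(chloro)diphenylsilane, CC(C)(C)[Si](Cl)(c1ccccc1)c1ccccc1
Why: Imidazole-mediated silylation of the primary alcohol is too mild for retro-aldol or epimerisation, and the TBDPS ether is chosen because it should survive the acid of step 4 and be removable later by fluoride.

Step 4
Reactants: 8 silylvinyl ketone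
Product: 9 (2S,3R)-2-{[tert-butyl(diphenyl)silyl]oxymethyl}-3-ethenyl-3-methylcyclopentan-1-one
Conditions: CF3CO2H (5 equiv), CH2Cl2, 0 → 22 °C
Reagents that add atoms: none
Why: Acid-mediated protodesilylation of the vinylsilane (ipso protonation, β-silyl cation, loss of silicon) unmasks the plain vinyl group needed for step 6, while the ketone and the TBDPS ether tolerate the acid and the hindered C5–H is not expected to enolise at this temperature.

Step 5
Reactants: 9 vinyl ketone; 10 isopropylmagnesium chloride
Product: 11 (1R,2S,3R)-2-{[tert-butyl(diphenyl)silyl]oxymethyl}-3-ethenyl-3-methyl-1-(propan-2-yl)cyclopentan-1-ol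
Conditions: LaCl3·2LiCl (1 equiv), THF, 0 °C
Reagents that add atoms: none
Why: Lanthanide-promoted Grignard 1,2-addition suppresses enolisation and β-hydride reduction of the hindered ketone, and isopropyl should enter anti to the adjacent C5 CH2OSi group and the C1 methyl, which places the new C4 hydroxyl cis to both.

Step 6
Reactants: 11 vinyl carbinol
Product: 13 (1R,2S,3R)-2-{[tert-butyl(diphenyl)silyl]oxymethyl}-3-(2-hydroxyethyl)-3-methyl-1-(propan-2-yl)cyclopentan-1-ol, via alkylborane 12 (not isolated)
Conditions: 9-BBN (3 equiv), THF, 0 → 50 °C; then NaOH, H2O2, 0 °C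
Reagents that add atoms: hydrogen peroxide, OO
Why: Anti-Markovnikov hydroboration–oxidation puts oxygen on the terminal vinyl carbon, the future C9, while the free tertiary hydroxyl only consumes borane and no stereocentre is formed.

Step 7
Reactants: 13 diol
Product: 14 2-[(1R,2S,3R)-2-{[tert-butyl(diphenyl)silyl]oxymethyl}-3-hydroxy-1-methyl-3-(propan-2-yl)cyclopentyl]acetaldehyde
Conditions: Dess–Martin periodinane, NaHCO3, CH2Cl2, 0 → 22 °C
Reagents that add atoms: none
Why: Buffered Dess–Martin oxidation takes the primary alcohol to the aldehyde, the tertiary hydroxyl cannot be oxidised, and its trans relation to the C10 arm rules out lactol formation.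

Step 8
Reactants: 14 aldehyde; 15 isopropenylmagnesium bromide
Product: 16 1-[(1R,2S,3R)-2-{[tert-butyl(diphenyl)silyl]oxymethyl}-3-hydroxy-1-methyl-3-(propan-2-yl)cyclopentyl]-3-methylbut-3-en-2-ol (C9 epimers)
Conditions: 15 (2.5 equiv), THF, −78 → −20 °C
Reagents that add atoms: none
Why: Grignard 1,2-addition to the aldehyde follows deprotonation of the tertiary hydroxyl by the first equivalent, and the new C9 carbinol may form as an epimer mixture because C9 is oxidised in step 10.

Step 9
Reactants: 16 allylic alcohol
Product: 17 (1R,2S,3R)-3-(2-hydroxy-3-methylbut-3-en-1-yl)-2-(hydroxymethyl)-3-methyl-1-(propan-2-yl)cyclopentan-1-ol (C9 epimers)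
Conditions: TBAF, THF, 22 °C
Reagents that add atoms: none
Why: Fluoride-mediated desilylation removes the only silicon group left, and nothing else in the molecule responds to TBAF.

Step 10
Reactants: 17 triol
Product: 18 (1R,2R,5R)-2-hydroxy-5-methyl-5-(3-methyl-2-oxobut-3-en-1-yl)-2-(propan-2-yl)cyclopentane-1-carbaldehyde
Conditions: Dess–Martin periodinane (3 equiv), NaHCO3, CH2Cl2, 0 → 22 °C
Reagents that add atoms: none
Why: One Dess–Martin oxidation converts the primary C6 alcohol to the aldehyde and the secondary allylic C9 alcohol to the isopropenyl ketone, the tertiary C4 hydroxyl being inert and the bicarbonate buffer guarding against retro-aldol cleavage and C5 epimerisation.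

Step 11
Reactants: 18 keto aldehyde
Product: 19 (1R,2R,5R)-2-hydroxy-5-methyl-5-(3-methyl-2-oxobut-3-en-1-yl)-2-(propan-2-yl)cyclopentane-1-carboxylic acid
Conditions: NaClO2, NaH2PO4, 2-methyl-2-butene, t-BuOH/H2O, 0 °C
Reagents that add atoms: sodium chlorite, [Na+].[O-]Cl=O
Why: Pinnick oxidation is selective for the aldehyde, leaves the electron-poor enone and the tertiary alcohol alone, and its weakly acidic buffer should neither epimerise C5 nor cleave the β-hydroxy acid.

Step 12
Reactants: 19 keto acid; 20 N-(phenylseleno)phthalimide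
Product: 21 Se-phenyl (1R,2R,5R)-2-hydroxy-5-methyl-5-(3-methyl-2-oxobut-3-en-1-yl)-2-(propan-2-yl)cyclopentane-1-carboselenoate
Conditions: 20, Bu3P, CH2Cl2, −20 °C (premixed); then 19, → 0 °C
Reagents that add atoms: none
Why: Phosphine-mediated selenoesterification (acyloxyphosphonium attacked by phenylselenolate) with the phthalimide-based reagent releases no free selenol, premixing leaves little free phosphine to add to the enone, and the hindered tertiary hydroxyl is not activated.

Step 13
Reactants: 21 selenoester
Product: 22 (1R,4R,5R)-4-hydroxydaucane-6,9-dione (trans-fused, C8 epimers)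
Conditions: (Me3Si)3SiH (syringe pump), V-70 azo initiator (cat.), toluene (5 mM), 35 °C
Reagents that add atoms: none
Why: An initiator-derived (Me3Si)3Si radical abstracts the phenylseleno group of 21 to give the C6 acyl radical, which adds to C7, the unsubstituted alkene terminus of the isopropenyl ketone, and the resulting tertiary α-keto radical at C8 takes hydrogen from the silane and so regenerates the chain carrier. The closest known reaction type is the stannane- or silane-mediated cyclisation of phenyl selenoesters onto acrylate- and enone-type acceptors, for which 7-endo closures are on record. The cycloheptane ring (C5–C6–C7–C8–C9–C10–C1) closes in the 7-endo-trig mode, both alkene carbons ending up in the ring. The only new stereocentre, C8, comes from unselective hydrogen transfer to a planar radical and is carried as a mixture until it becomes sp2 in step 16, while the trans ring fusion is inherited from the trans C5/C1 substituents of the cyclopentane, which neutral radical conditions cannot epimerise. The step needs 7-endo over 6-exo attack and ring closure over decarbonylation or direct reduction of the acyl radical: attack at C8 would be polarity-mismatched and would create a quaternary carbon, and the low temperature, the high dilution and the slow hydrogen donor favour closure over the escape routes.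

Step 14
Reactants: 22 dione
Product: 23 (1R,4R,5S,6S)-4,6-dihydroxydaucan-9-one (C8 epimers; 6-OH cis to H5 and anti to the 4-OH)
Conditions: Me4NBH(OAc)3, MeCN/AcOH (1:1), −20 → 0 °C
Reagents that add atoms: none
Why: In this hydroxyl-directed (Evans–Saksena) reduction the C4 alkoxyborohydride delivers hydride intramolecularly to the C6 carbonyl on the side of the C4 oxygen, which should give the 1,3-anti diol, while the undirected C9 ketone is not reduced by this reagent.

Step 15
Reactants: 23 hydroxy ketone; 24 4-methoxybenzoyl chloride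
Product: 25 (1R,4R,5S,6S)-4-hydroxy-9-oxodaucan-6-yl 4-methoxybenzoate (C8 epimers)
Conditions: Et3N, DMAP, CH2Cl2, 22 °C
Reagents that add atoms: none
Why: DMAP-catalysed acylation takes place at the secondary C6 hydroxyl because the tertiary C4 hydroxyl is too hindered, and any transannular 6,9-hemiketal is in equilibrium with the open hydroxy ketone that is esterified.

Step 16
Reactants: 25 keto ester
Product: 26 (1R,4R,5S,6S)-4-hydroxy-9-oxodauc-7-en-6-yl 4-methoxybenzoate
Conditions: IBX, DMSO, 70 °C
Reagents that add atoms: none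
Why: IBX-mediated α,β-dehydrogenation of the C9 ketone can only run toward C8 because C10 has no β-hydrogen (C1 is quaternary), the conjugated endocyclic C7=C8 enone is the expected product, and both C8 epimers converge on it.

Step 17
Reactants: 26 enone
Product: 27 (1R,4R,5S,6S,9R)-4,9-dihydroxydauc-7-en-6-yl 4-methoxybenzoate (target)
Conditions: NaBH4, CeCl3·7H2O, MeOH, −78 °C
Reagents that add atoms: none
Why: Luche reduction gives 1,2-reduction of the enone without touching the aryl ester, and hydride is expected to approach C9 anti to the angular C1 methyl that flanks it across C10, which places the 9-hydroxyl cis to that methyl.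

Compound list
1 | 3-methylcyclopent-2-en-1-one | CC1=CC(=O)CC1 | starting material
2 | ethynyltrimethylsilane | C#C[Si](C)(C)C | starting material
3 | diisobutyl[1-(trimethylsilyl)ethenyl]alane | C=C([Si](C)(C)C)[Al](CC(C)C)CC(C)C | intermediate
4 | diisobutylaluminium (S)-3-methyl-3-[1-(trimethylsilyl)ethenyl]cyclopent-1-en-1-olate | C=C([Si](C)(C)C)[C@@]1(C)CCC(O[Al](CC(C)C)CC(C)C)=C1 | intermediate
5 | (S)-trimethyl({3-methyl-3-[1-(trimethylsilyl)ethenyl]cyclopent-1-en-1-yl}oxy)silane | C=C([Si](C)(C)C)[C@@]1(C)CCC(O[Si](C)(C)C)=C1 | intermediate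
6 | formaldehyde | C=O | starting material
7 | (2S,3S)-2-(hydroxymethyl)-3-methyl-3-[1-(trimethylsilyl)ethenyl]cyclopentan-1-one | C=C([Si](C)(C)C)[C@@]1(C)CCC(=O)[C@@H]1CO | intermediate
8 | (2S,3S)-2-{[tert-butyl(diphenyl)silyl]oxymethyl}-3-methyl-3-[1-(trimethylsilyl)ethenyl]cyclopentan-1-one | C=C([Si](C)(C)C)[C@@]1(C)CCC(=O)[C@@H]1CO[Si](c2ccccc2)(c3ccccc3)C(C)(C)C | intermediate
9 | (2S,3R)-2-{[tert-butyl(diphenyl)silyl]oxymethyl}-3-ethenyl-3-methylcyclopentan-1-one | C=C[C@@]1(C)CCC(=O)[C@@H]1CO[Si](c2ccccc2)(c3ccccc3)C(C)(C)C | intermediate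
10 | isopropylmagnesium chloride | CC(C)[Mg]Cl | starting material
11 | (1R,2S,3R)-2-{[tert-butyl(diphenyl)silyl]oxymethyl}-3-ethenyl-3-methyl-1-(propan-2-yl)cyclopentan-1-ol | C=C[C@@]1(C)CC[C@@](O)(C(C)C)[C@@H]1CO[Si](c2ccccc2)(c3ccccc3)C(C)(C)C | intermediate
12 | B-alkyl-9-borabicyclo[3.3.1]nonane adduct of 11 (boron on the terminal carbon) | C(C[C@@]1(C)CC[C@@](O)(C(C)C)[C@@H]1CO[Si](c2ccccc2)(c3ccccc3)C(C)(C)C)B4C5CCCC4CCC5 | intermediate
13 | (1R,2S,3R)-2-{[tert-butyl(diphenyl)silyl]oxymethyl}-3-(2-hydroxyethyl)-3-methyl-1-(propan-2-yl)cyclopentan-1-ol | OCC[C@@]1(C)CC[C@@](O)(C(C)C)[C@@H]1CO[Si](c2ccccc2)(c3ccccc3)C(C)(C)C | intermediate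
14 | 2-[(1R,2S,3R)-2-{[tert-butyl(diphenyl)silyl]oxymethyl}-3-hydroxy-1-methyl-3-(propan-2-yl)cyclopentyl]acetaldehyde | O=CC[C@@]1(C)CC[C@@](O)(C(C)C)[C@@H]1CO[Si](c2ccccc2)(c3ccccc3)C(C)(C)C | intermediate
15 | isopropenylmagnesium bromide | CC(=C)[Mg]Br | starting material
16 | 1-[(1R,2S,3R)-2-{[tert-butyl(diphenyl)silyl]oxymethyl}-3-hydroxy-1-methyl-3-(propan-2-yl)cyclopentyl]-3-methylbut-3-en-2-ol (C9 epimers) | C=C(C)C(O)C[C@@]1(C)CC[C@@](O)(C(C)C)[C@@H]1CO[Si](c2ccccc2)(c3ccccc3)C(C)(C)C | intermediate
17 | (1R,2S,3R)-3-(2-hydroxy-3-methylbut-3-en-1-yl)-2-(hydroxymethyl)-3-methyl-1-(propan-2-yl)cyclopentan-1-ol (C9 epimers) | C=C(C)C(O)C[C@@]1(C)CC[C@@](O)(C(C)C)[C@@H]1CO | intermediate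
18 | (1R,2R,5R)-2-hydroxy-5-methyl-5-(3-methyl-2-oxobut-3-en-1-yl)-2-(propan-2-yl)cyclopentane-1-carbaldehyde | C=C(C)C(=O)C[C@@]1(C)CC[C@@](O)(C(C)C)[C@@H]1C=O | intermediate
19 | (1R,2R,5R)-2-hydroxy-5-methyl-5-(3-methyl-2-oxobut-3-en-1-yl)-2-(propan-2-yl)cyclopentane-1-carboxylic acid | C=C(C)C(=O)C[C@@]1(C)CC[C@@](O)(C(C)C)[C@@H]1C(=O)O | intermediate
20 | N-(phenylseleno)phthalimide | O=C1c2ccccc2C(=O)N1[Se]c3ccccc3 | starting material
21 | Se-phenyl (1R,2R,5R)-2-hydroxy-5-methyl-5-(3-methyl-2-oxobut-3-en-1-yl)-2-(propan-2-yl)cyclopentane-1-carboselenoate | C=C(C)C(=O)C[C@@]1(C)CC[C@@](O)(C(C)C)[C@@H]1C(=O)[Se]c2ccccc2 | intermediate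
22 | (1R,4R,5R)-4-hydroxydaucane-6,9-dione (trans-fused; C8 epimers) | O=C1CC(C)C(=O)C[C@@]2(C)CC[C@@](O)(C(C)C)[C@H]12 | intermediate
23 | (1R,4R,5S,6S)-4,6-dihydroxydaucan-9-one (C8 epimers) | O[C@H]1CC(C)C(=O)C[C@@]2(C)CC[C@@](O)(C(C)C)[C@H]12 | intermediate
24 | 4-methoxybenzoyl chloride | COc1ccc(cc1)C(Cl)=O | starting material
25 | (1R,4R,5S,6S)-4-hydroxy-9-oxodaucan-6-yl 4-methoxybenzoate (C8 epimers) | COc1ccc(C(=O)O[C@H]2CC(C)C(=O)C[C@@]3(C)CC[C@@](O)(C(C)C)[C@H]23)cc1 | intermediate
26 | (1R,4R,5S,6S)-4-hydroxy-9-oxodauc-7-en-6-yl 4-methoxybenzoate | COc1ccc(C(=O)O[C@H]2C=C(C)C(=O)C[C@@]3(C)CC[C@@](O)(C(C)C)[C@H]23)cc1 | intermediate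
27 | (1R,4R,5S,6S,9R)-4,9-dihydroxydauc-7-en-6-yl 4-methoxybenzoate | COc1ccc(C(=O)O[C@H]2C=C(C)[C@H](O)C[C@@]3(C)CC[C@@](O)(C(C)C)[C@H]23)cc1 | target

Total step count: 17. Longest linear sequence: 17 steps (1 → 27).

Steps most likely to fail

Step 13. The acyl radical, flanked by two fully substituted carbons, may lose carbon monoxide or be reduced before the slow 7-endo closure takes place. The fallback closes the same ring by olefin metathesis at C7=C8 instead. It sets out from keto aldehyde 18: vinylmagnesium bromide at −78 °C adds to the aldehyde to give the C6 vinyl carbinol F1 (C6 epimers). The second-generation Grubbs catalyst then joins the vinyl group and the isopropenyl ketone to give the 6-hydroxy-7-en-9-one F2. Dess–Martin oxidation gives the 7-ene-6,9-dione F3, and the C4-hydroxyl-directed reduction with Me4NBH(OAc)3 gives the 6-hydroxy enone F4 with the 6-OH anti to the 4-OH. DMAP-catalysed acylation with 24 returns to the route at enone 26.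

Step 12. Conjugate addition of selenolate or phosphine to the isopropenyl ketone, or lactonisation of the activated β-hydroxy acid, may consume the material before the selenoester forms. The fallback avoids selenium and makes the acyl radical from the formyl C–H bond. It sets out from keto aldehyde 18: tetrabutylammonium decatungstate (2 mol %) in acetonitrile under 390 nm light abstracts the aldehyde hydrogen, the acyl radical cyclises as in step 13, and the reduced photocatalyst returns hydrogen to C8. This comes back to the route at dione 22 and bypasses 19 and 21.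

Step 17. Poor facial selectivity in hydride addition to the flexible cycloheptenone would erode the C9 configuration. The fallback replaces substrate control by catalyst control. It sets out from enone 26: Corey–Bakshi–Shibata reduction with (S)-2-methyl-CBS-oxazaborolidine and catecholborane in toluene at −78 °C, with the alkenyl carbon C8 as the large group and C10 as the small one, is expected to give the 9R alcohol and comes back to the route at 27.

Further compounds
F1 | step 13 | 1-[(1R,2S,3R)-3-hydroxy-2-(1-hydroxyprop-2-en-1-yl)-1-methyl-3-(propan-2-yl)cyclopentyl]-3-methylbut-3-en-2-one (C6 epimers) | C=C(C)C(=O)C[C@@]1(C)CC[C@@](O)(C(C)C)[C@@H]1C(O)C=C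
F2 | step 13 | (1R,4R,5S)-4,6-dihydroxydauc-7-en-9-one (C6 epimers) | OC1C=C(C)C(=O)C[C@@]2(C)CC[C@@](O)(C(C)C)[C@H]12
F3 | step 13 | (1R,4R,5R)-4-hydroxydauc-7-ene-6,9-dione | O=C1C=C(C)C(=O)C[C@@]2(C)CC[C@@](O)(C(C)C)[C@H]12
F4 | step 13 | (1R,4R,5S,6S)-4,6-dihydroxydauc-7-en-9-one | O[C@H]1C=C(C)C(=O)C[C@@]2(C)CC[C@@](O)(C(C)C)[C@H]12
F0 | step 12 | none | none
F0 | step 17 | none | none
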